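**Retrosynthetic overview**
1. Target ⇐ bis-silyl ether 23: both aldehydes come from one Swern oxidation of the C11/C12 triethylsilyl ethers, and the Z-cinnamate from semihydrogenation of a C1 phenylpropiolate.
2. Triol 18 ⇐ Δ7 diester 17 ⇐ Δ8 diester 15: C9 is set by kinetic protonation of a dienolate, and C12 is introduced by carbonylation of an enol triflate.
3. Ring A is not built: 2,5-dimethyl-1,4-benzoquinone already carries C10-CH3, C3-CH3 and both oxygens (C4=O → C=CH2, C1=O → 1β-OH).
4. Key step: catalytic enantioselective Diels–Alder reaction of the quinone (ring A) with an ester-bearing 2-silyloxydiene forms ring B and the quaternary C10 in one step.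
5. The diene comes from acrolein and methyl acetate in three steps.

Assumption: drimane-type numbering is used (C1 = carbinol carbon, C3 = CH(CH3), C4 = C(=CH2), C5 = ring-fusion CH, C8/C9 carry C12/C11, C10 = quaternary carbon, β = face of the C10 methyl; the target is 1R,3S,5S,9R,10S), and the (S)-oxazaborolidinium catalyst is taken to give the (10S) adduct, its mirror image being used if the opposite sense is found.

**Route**

Step 1
Reactants: 1 methyl acetate; 2 acrolein (prop-2-enal)
Product: 4 methyl 3-hydroxypent-4-enoate (racemic), via lithium enolate of methyl acetate 3 (not isolated)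
Conditions: LiN(iPr)2, THF, −78 °C; then 2; AcOH quench at −78 °C
Reagents that add atoms: none
Why: Aldol addition; the lithium ester enolate adds 1,2 to acrolein at low temperature, and the racemic carbinol centre is removed in step 2.

Step 2
Reactants: 4 methyl 3-hydroxypent-4-enoate
Product: 5 methyl 3-oxopent-4-enoate
Conditions: CrO3, H2SO4, acetone, 0 °C; used at once
Reagents that add atoms: none
Why: Chromic acid (Jones) oxidation of the secondary allylic alcohol gives the vinyl β-keto ester.

Step 3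
Reactants: 5 methyl 3-oxopent-4-enoate
Product: 7 methyl (2Z)-3-[(triisopropylsilyl)oxy]penta-2,4-dienoate, via sodium dienolate 6 (not isolated)
Conditions: NaN(SiMe3)2, THF, −78 °C; then iPr3SiOSO2CF3, −78 → 0 °C
Reagents that add atoms: triisopropylsilyl trifluoromethanesulfonate, CC(C)[Si](C(C)C)(C(C)C)OS(=O)(=O)C(F)(F)F
Why: O-silylation of the sodium-chelated enolate gives the silyl dienol ether with OSi and CO2CH3 cis (Z), so the ester sits "outside" on the s-cis diene.

Step 4
Reactants: 7 methyl (2Z)-3-[(triisopropylsilyl)oxy]penta-2,4-dienoate; 8 2,5-dimethyl-1,4-benzoquinone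
Product: 9 cis-fused adduct (C1=O, C4=O, C2=C3 with 3-CH3, C7=C8 with 8-OSi(iPr)3, 9α-CO2CH3, 10β-CH3, 5β-H)
Conditions: (S)-1-(2-methylphenyl)-3,3-diphenyltetrahydro-1H,3H-pyrrolo[1,2-c][1,3,2]oxazaborole (20 mol %), HN(SO2CF3)2 (20 mol %), CH2Cl2, −78 → −20 °C
Reagents that add atoms: none
Why: Catalytic enantioselective Diels–Alder reaction, extended here to an ester-substituted silyloxydiene: the oxazaborolidinium ion binds a quinone carbonyl beside its α-C–H, the silyloxy-activated diene terminus bonds to the methyl-bearing β-carbon (C9–C10), and the shielded quinone face fixes C10; endo addition gives the cis fusion and the 9α-ester, which are corrected in steps 5 and 8/10.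

Step 5
Reactants: 9 cis-fused adduct
Product: 10 trans-fused ene-dione (as 9 but 5α-H)
Conditions: 1,8-diazabicyclo[5.4.0]undec-7-ene (10 mol %), CH2Cl2, 0 °C → rt
Reagents that add atoms: none
Why: Base-catalysed epimerization α to the C4 ketone through its dienolate; the trans-fused isomer is expected to be favoured as in related angular-methyl quinone–diene adducts, because the ring B double bond lies opposite the fusion bond, and the less acidic C9–H is untouched.

Step 6
Reactants: 10 trans-fused ene-dione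
Product: 11 trans-fused 1,4-dione (3β-CH3, 5α-H, 10β-CH3, 9α-CO2CH3, C7=C8 silyl enol ether)
Conditions: Zn dust, AcOH (10 equiv), THF, 0 °C → rt
Reagents that add atoms: none
Why: Dissolving-metal (Zn/AcOH) reduction of the ene-dione C2=C3 bond; ketonization at C3 by axial protonation, which is also the thermodynamic outcome, puts the methyl equatorial (3β).

Step 7
Reactants: 11 trans-fused 1,4-dione
Product: 12 4-methylidene 1-ketone (3β-CH3, 5α-H, 9α-CO2CH3, 8-OSi(iPr)3, C7=C8)
Conditions: Zn, CH2Br2, TiCl4, THF/CH2Cl2, 0 °C → rt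
Reagents that add atoms: dibromomethane, BrCBr
Why: Takai–Lombardo methylenation, non-basic so C3, C5 and C9 are not epimerized; only C4 reacts because the C1 carbonyl is screened on the β face by the angular methyl and on the α face by the syn-axial 9α-ester.

Step 8
Reactants: 12 4-methylidene 1-ketone
Product: 14 C8 enol triflate (C8=C9; 9-CO2CH3; 1-oxo; 4-methylidene), via tetrabutylammonium enolate 13 (not isolated)
Conditions: Bu4NF, THF, −78 °C; then PhN(SO2CF3)2, −78 °C → rt
Reagents that add atoms: N-phenylbis(trifluoromethanesulfonimide), O=S(=O)(N(c1ccccc1)S(=O)(=O)C(F)(F)F)C(F)(F)F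
Why: Fluoride desilylation gives the delocalized β-keto ester enolate (C9 becomes sp2, so its configuration is erased), which is O-sulfonylated to the enol triflate.

Step 9
Reactants: 14 C8 enol triflate
Product: 15 Δ8 dimethyl 11,12-diester (C8=C9; 1-oxo; 4-methylidene; 3β-CH3; 5α-H)
Conditions: Pd(OAc)2 (5 mol %), 1,3-bis(diphenylphosphino)propane, CO (1 atm), MeOH, Et3N, DMF, 60 °C
Reagents that add atoms: carbon monoxide, [C-]#[O+]; methanol, CO
Why: Pd-catalysed alkoxycarbonylation (oxidative addition of zerovalent palladium to C–OTf, CO insertion, methanolysis) installs C12.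

Step 10
Reactants: 15 Δ8 dimethyl 11,12-diester
Product: 17 Δ7 diester (C7=C8; 9β-CO2CH3; 9α-H; 1-oxo; 4-methylidene), via dilithium bis-enolate 16 (not isolated)
Conditions: LiN(iPr)2 (2.5 equiv), THF, −78 °C; then AcOH in THF, −78 °C
Reagents that add atoms: none
Why: Deconjugative protonation; γ-deprotonation at C7 gives the ester dienolate (the C1 ketone is held as its enolate), and kinetic α-protonation at C9 occurs axially from the α face, anti to the axial C10 methyl, giving 9α-H.

Step 11
Reactants: 17 Δ7 diester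
Product: 18 triol (1β-OH, 11-OH, 12-OH; C7=C8; 4-methylidene)
Conditions: LiAlH4, THF, −78 → 0 °C
Reagents that add atoms: none
Why: Hydride reduction; the C1 ketone is reduced first at −78 °C by axial attack from the open α face (equatorial 1β-OH), then both esters are reduced 1,2 to primary alcohols on warming.

Step 12
Reactants: 18 triol
Product: 19 11,12-bis(triethylsilyl) ether with free 1β-OH
Conditions: Et3SiCl (2.1 equiv), imidazole, CH2Cl2, −40 → 0 °C
Reagents that add atoms: chlorotriethylsilane, CC[Si](Cl)(CC)CC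
Why: Selective silylation; the two primary hydroxyls react, while the secondary C1–OH next to the quaternary carbon does not at low temperature.

Step 13
Reactants: 19 11,12-bis(triethylsilyl) ether; 20 3-phenylprop-2-ynoic acid
Product: 22 1β-(3-phenylprop-2-ynoate) of 19, via O-acylisourea 21 (not isolated)
Conditions: N,N'-dicyclohexylcarbodiimide, 4-(dimethylamino)pyridine (10 mol %), CH2Cl2, 0 °C → rt
Reagents that add atoms: none
Why: Steglich esterification of the hindered equatorial alcohol; the alkynoate avoids the Z/E lability of a cis-cinnamoyl electrophile.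

Step 14
Reactants: 22 1β-(3-phenylprop-2-ynoate)
Product: 23 1β-[(Z)-3-phenylprop-2-enoate] 11,12-bis(triethylsilyl) ether
Conditions: H2 (1 atm), Pd on CaCO3 poisoned with Pb(OAc)2, quinoline, EtOAc, rt
Reagents that add atoms: none
Why: Lindlar-type syn semihydrogenation sets the Z alkene; the isolated 1,1-disubstituted and trisubstituted alkenes are not reduced on the poisoned catalyst.

Step 15
Reactants: 23 1β-[(Z)-3-phenylprop-2-enoate] 11,12-bis(triethylsilyl) ether
Product: 25 target dialdehyde, via bis(alkoxysulfonium) dichloride 24 (not isolated)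
Conditions: (COCl)2, DMSO, CH2Cl2, −78 → −30 °C; then Et3N, −78 → 0 °C; cold neutral work-up
Reagents that add atoms: none
Why: Swern oxidation; primary triethylsilyl ethers are cleaved by the chlorosulfonium reagent and oxidized directly, so both aldehydes form together without lactol formation, and the cold work-up preserves the base-labile C9 centre.

**Compound list**

1 | methyl acetate | CC(=O)OC | starting material
2 | acrolein (prop-2-enal) | C=CC=O | starting material
3 | lithium enolate of methyl acetate | C=C([O-])OC.[Li+] | intermediate (not isolated)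
4 | methyl 3-hydroxypent-4-enoate (racemic) | C=CC(O)CC(=O)OC | intermediate
5 | methyl 3-oxopent-4-enoate | C=CC(=O)CC(=O)OC | intermediate
6 | sodium (Z)-dienolate of 5 | C=C/C([O-])=C/C(=O)OC.[Na+] | intermediate (not isolated)
7 | methyl (2Z)-3-[(triisopropylsilyl)oxy]penta-2,4-dienoate | C=C/C(O[Si](C(C)C)(C(C)C)C(C)C)=C/C(=O)OC | intermediate
8 | 2,5-dimethyl-1,4-benzoquinone | CC1=CC(=O)C(C)=CC1=O | starting material
9 | cis-fused adduct: 1,4-dioxo, C2=C3 (3-CH3), C7=C8 (8-OSi(iPr)3), 9α-CO2CH3, 10β-CH3, 5β-H | O=C1C(C)=CC(=O)[C@]2(C)[C@H](C(=O)OC)C(O[Si](C(C)C)(C(C)C)C(C)C)=CC[C@H]12 | intermediate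
10 | trans-fused ene-dione: as 9 but 5α-H | O=C1C(C)=CC(=O)[C@]2(C)[C@H](C(=O)OC)C(O[Si](C(C)C)(C(C)C)C(C)C)=CC[C@@H]12 | intermediate
11 | trans-fused 1,4-dione: 3β-CH3, 5α-H, 10β-CH3, 9α-CO2CH3, C7=C8 (8-OSi(iPr)3) | O=C1[C@@H](C)CC(=O)[C@]2(C)[C@H](C(=O)OC)C(O[Si](C(C)C)(C(C)C)C(C)C)=CC[C@@H]12 | intermediate
12 | 4-methylidene 1-ketone: 3β-CH3, 5α-H, 9α-CO2CH3, C7=C8 (8-OSi(iPr)3) | C=C1[C@@H](C)CC(=O)[C@]2(C)[C@H](C(=O)OC)C(O[Si](C(C)C)(C(C)C)C(C)C)=CC[C@@H]12 | intermediate
13 | tetrabutylammonium enolate of the 8-oxo 9-carboxylate (C8=C9) | C=C1[C@@H](C)CC(=O)[C@]2(C)C(C(=O)OC)=C([O-])CC[C@@H]12.CCCC[N+](CCCC)(CCCC)CCCC | intermediate (not isolated)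
14 | C8 enol triflate: C8=C9, 9-CO2CH3, 1-oxo, 4-methylidene | C=C1[C@@H](C)CC(=O)[C@]2(C)C(C(=O)OC)=C(OS(=O)(=O)C(F)(F)F)CC[C@@H]12 | intermediate
15 | Δ8 dimethyl 11,12-diester: C8=C9, 1-oxo, 4-methylidene, 3β-CH3, 5α-H, 10β-CH3 | C=C1[C@@H](C)CC(=O)[C@]2(C)C(C(=O)OC)=C(C(=O)OC)CC[C@@H]12 | intermediate
16 | dilithium bis-enolate (C1 enolate and C11 ester dienolate) | C=C1[C@@H](C)C=C([O-])[C@]2(C)C(=C([O-])OC)C(C(=O)OC)=CC[C@@H]12.[Li+].[Li+] | intermediate (not isolated)
17 | Δ7 diester: C7=C8, 9β-CO2CH3 (9α-H), 8-CO2CH3, 1-oxo, 4-methylidene | C=C1[C@@H](C)CC(=O)[C@]2(C)[C@@H](C(=O)OC)C(C(=O)OC)=CC[C@@H]12 | intermediate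
18 | triol: 1β-OH, 9β-CH2OH, 8-CH2OH, C7=C8, 4-methylidene, 3β-CH3 | C=C1[C@@H](C)C[C@@H](O)[C@]2(C)[C@@H](CO)C(CO)=CC[C@@H]12 | intermediate
19 | 11,12-bis(triethylsilyl) ether of 18 | C=C1[C@@H](C)C[C@@H](O)[C@]2(C)[C@@H](CO[Si](CC)(CC)CC)C(CO[Si](CC)(CC)CC)=CC[C@@H]12 | intermediate
20 | 3-phenylprop-2-ynoic acid (phenylpropiolic acid) | OC(=O)C#Cc1ccccc1 | starting material
21 | O-acylisourea of 20 and dicyclohexylcarbodiimide | O=C(C#Cc1ccccc1)OC(=NC1CCCCC1)NC1CCCCC1 | intermediate (not isolated)
22 | 1β-(3-phenylprop-2-ynoate) of 19 | C=C1[C@@H](C)C[C@@H](OC(=O)C#Cc2ccccc2)[C@]2(C)[C@@H](CO[Si](CC)(CC)CC)C(CO[Si](CC)(CC)CC)=CC[C@@H]12 | intermediate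
23 | 1β-[(Z)-3-phenylprop-2-enoate] 11,12-bis(triethylsilyl) ether | C=C1[C@@H](C)C[C@@H](OC(=O)/C=C\c2ccccc2)[C@]2(C)[C@@H](CO[Si](CC)(CC)CC)C(CO[Si](CC)(CC)CC)=CC[C@@H]12 | intermediate
24 | 11,12-bis(dimethylalkoxysulfonium) dichloride of the Z-cinnamate | C=C1[C@@H](C)C[C@@H](OC(=O)/C=C\c2ccccc2)[C@]2(C)[C@@H](CO[S+](C)C)C(CO[S+](C)C)=CC[C@@H]12.[Cl-].[Cl-] | intermediate (not isolated)
25 | target: (1R,3S,5S,9R,10S)-1β-[(Z)-cinnamoyloxy]-3β,10β-dimethyl-4-methylidene-Δ7-octalin-8,9β-dicarbaldehyde | C=C1[C@@H](C)C[C@@H](OC(=O)/C=C\c2ccccc2)[C@]2(C)[C@@H](C=O)C(C=O)=CC[C@@H]12 | target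

**Totals**

Total step count: 15. Longest linear sequence: 15 steps (1 and 2 to 25; compounds 8 and 20 are bought).

**Three steps most likely to fail**

Step 4. The ester makes the diene less nucleophilic and bulkier than the parent 2-silyloxybutadiene, and its carbonyl can compete for the boron catalyst, so rate and enantioselectivity are unproven. The fallback takes absolute configuration from a resolution instead of from the catalyst. It sets out from 7 and 8, which are combined with the same oxazaborolidinium triflimide prepared from racemic α,α-diphenylprolinol at higher loading and temperature, giving the racemic cis-fused adduct F1. F1 is separated by preparative chromatography on a cellulose tris(3,5-dimethylphenylcarbamate) phase, and the (10S) enantiomer is compound 9, where the route is rejoined.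

Step 5. The cis/trans equilibrium of this particular ene-dione is not known and could lie on the cis side. The fallback replaces thermodynamic epimerization by dehydrogenation followed by face-selective hydrogenation. It sets out from 9, which is treated with Bu4NF and then PhN(SO2CF3)2 to give, through the tetrabutylammonium enolate F2, the cis-fused ene-dione enol triflate F3. Carbonylation of F3 (Pd(OAc)2, 1,3-bis(diphenylphosphino)propane, CO, MeOH, Et3N) gives the cis-fused ene-dione Δ8 diester F4. 2-Iodoxybenzoic acid in DMSO at 70 °C dehydrogenates the C4 ketone, whose only α-hydrogen is at C5, to the C5=C6 triene-dione F5. Hydrogen over Pd on carbon then adds to C5=C6 from the α face, opposite the angular methyl, and to C2=C3, while the tetrasubstituted diester alkene is left, giving the trans-fused 1,4-dione Δ8 diester F6. Methylenation of its C4 ketone with Zn, CH2Br2 and TiCl4 gives compound 15, where the route is rejoined.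

Step 10. Protonation of the dienolate could occur at C7 (returning 15) or from the β face. The fallback locks C9 through a lactone to the C1 oxygen. It sets out from 15: NaBH4 in MeOH at −20 °C reduces the C1 ketone from the α face, and the resulting 1β-hydroxy Δ8 diester F7 closes onto the neighbouring C11 ester to give the Δ8 γ-lactone F8. LiN(iPr)2 and then AcOH at −78 °C convert F8, through the lithium dienolate F9, into the Δ7 lactone F10; the five-membered ring can only stay closed when H-9 is α. LiAlH4 reduces the lactone and the C12 ester of F10 to triol 18, where the route is rejoined.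

**Further compounds**

F1 | step 4 | racemic cis-fused adduct (9 together with its mirror image) | O=C1C(C)=CC(=O)[C@]2(C)[C@H](C(=O)OC)C(O[Si](C(C)C)(C(C)C)C(C)C)=CC[C@H]12.O=C1C(C)=CC(=O)[C@@]2(C)[C@@H](C(=O)OC)C(O[Si](C(C)C)(C(C)C)C(C)C)=CC[C@@H]12
F2 | step 5 | tetrabutylammonium enolate of the cis-fused ene-dione β-keto ester | O=C1C(C)=CC(=O)[C@]2(C)C(C(=O)OC)=C([O-])CC[C@H]12.CCCC[N+](CCCC)(CCCC)CCCC
F3 | step 5 | cis-fused ene-dione C8 enol triflate | O=C1C(C)=CC(=O)[C@]2(C)C(C(=O)OC)=C(OS(=O)(=O)C(F)(F)F)CC[C@H]12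
F4 | step 5 | cis-fused ene-dione Δ8 dimethyl diester | O=C1C(C)=CC(=O)[C@]2(C)C(C(=O)OC)=C(C(=O)OC)CC[C@H]12
F5 | step 5 | triene-dione diester (C2=C3, C5=C6, C8=C9) | O=C1C(C)=CC(=O)[C@]2(C)C(C(=O)OC)=C(C(=O)OC)CC=C12
F6 | step 5 | trans-fused 1,4-dione Δ8 diester (3β-CH3, 5α-H) | O=C1[C@@H](C)CC(=O)[C@]2(C)C(C(=O)OC)=C(C(=O)OC)CC[C@@H]12
F7 | step 10 | 1β-hydroxy Δ8 diester | C=C1[C@@H](C)C[C@@H](O)[C@]2(C)C(C(=O)OC)=C(C(=O)OC)CC[C@@H]12
F8 | step 10 | Δ8 γ-lactone (C11 carbonyl to O1) 12-methyl ester | C=C1[C@@H](C)C[C@@H](O3)[C@]2(C)C(C3=O)=C(C(=O)OC)CC[C@@H]12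
F9 | step 10 | lithium dienolate of lactone F8 | C=C1[C@@H](C)C[C@@H](O3)[C@]2(C)C(=C3[O-])C(C(=O)OC)=CC[C@@H]12.[Li+]
F10 | step 10 | Δ7 γ-lactone 12-methyl ester (9α-H) | C=C1[C@@H](C)C[C@@H](O3)[C@]2(C)[C@@H](C3=O)C(C(=O)OC)=CC[C@@H]12
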